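**Retrosynthetic overview**

1. Feature: on the benzo ring of the chroman, O1 (on C8a) stands para to the C6 hydroxyl. The 6-hydroxychroman is therefore a hydroquinone monoether, the rearranged form of a para-quinol spiro ether that a simple 4-alkylphenol and a tertiary alcohol can give.
2. Side chain: the C5'–C6' bond of the C33 chain is cut into allylic bromide 9 and the anion of all-E-heptaprenyl phenyl sulfone 22; 22 comes from geranylgeranyl phenyl sulfone 16 and ω-bromofarnesyl silyl ether 13.
3. Key disconnection: C4–C4a of the dihydropyran, made by a 1,2-carbon shift in spirodienone 5 (dienone–phenol rearrangement).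
4. Spirodienone 5: C5–O1 from oxidative dearomatisation of phenol 4; the aryl–CH2 bond of 4 from hydroboration/Suzuki coupling of (R)-linalool, which supplies C2 with its configuration.
5. Ring order: benzene ring bought; spiro tetrahydrofuran (step 2); ring expansion to the dihydropyran (step 3); no ring is formed afterwards.

Key step: step 3

Remark: commercial (R)-(−)-linalool of high enantiomeric purity is assumed; the C–O bond at its carbinol carbon is never broken, so its purity should carry through to C2 of the target.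

**Route**

Step 1
Reactants: 1 (R)-linalool; 2 4-bromo-2,3-dimethylphenol
Product: 4 4-[(3R)-3-hydroxy-3,7-dimethyloct-6-en-1-yl]-2,3-dimethylphenol, via B-alkyl-9-BBN adduct 3 (not isolated)
Conditions: 9-BBN, THF, 0 °C to rt; then 2, Pd(OAc)2 (cat.), SPhos (cat.), aq K3PO4, THF/H2O, 65 °C
Reagents that add atoms: none
Why: 9-BBN hydroborates only the monosubstituted vinyl group at its terminus, and the B-alkyl borane should undergo B-alkyl Suzuki–Miyaura coupling with the aryl bromide under a zerovalent palladium/SPhos catalyst that tolerates the phenoxide and the free tertiary alcohol, the carbinol stereocenter being untouched.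

Step 2
Reactants: 4 4-[(3R)-3-hydroxy-3,7-dimethyloct-6-en-1-yl]-2,3-dimethylphenol
Product: 5 (2R)-2,6,7-trimethyl-2-(4-methylpent-3-en-1-yl)-1-oxaspiro[4.5]deca-6,9-dien-8-one (both epimers at spiro carbon C5)
Conditions: PhI(OAc)2, (CF3)2CHOH, 0 °C
Reagents that add atoms: none
Why: Oxidative dearomatisation of a para-alkylphenol with PhI(OAc)2 in a non-nucleophilic solvent gives a phenoxonium-type species that the tethered tertiary hydroxyl traps at the para carbon in a 5-exo spiroetherification; the spiro carbon forms without control, which is harmless because it becomes sp2 in step 3.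

Step 3
Reactants: 5 (2R)-2,6,7-trimethyl-2-(4-methylpent-3-en-1-yl)-1-oxaspiro[4.5]deca-6,9-dien-8-one
Product: 6 (2R)-2,7,8-trimethyl-2-(4-methylpent-3-en-1-yl)chroman-6-ol
Conditions: BF3·OEt2, CH2Cl2, −40 to 0 °C, argon; aq NaHCO3 quench
Reagents that add atoms: none
Why: BF3 binds the cross-conjugated carbonyl of 5 and turns the ring into a hydroxypentadienyl cation with positive charge on C6 and C10; the spiro-bound methylene C4 then shifts from C5 to the unsubstituted neighbour C10, the cation left on C5 is an oxocarbenium ion through the O1 lone pair, and loss of the C10 proton restores the arene and releases BF3. This is a dienone–phenol rearrangement of a 4-alkoxy-4-alkylcyclohexa-2,5-dienone, the same type as the acid-promoted conversion of para-quinol ethers and oxaspirodecadienones into hydroquinone monoethers. The dihydropyran is closed by ring expansion: the 1,2-carbon shift forms C4–C4a and enlarges the five-membered spiro ether by one ring carbon, with no new C–O bond. No stereocenter is made; the spiro centre vanishes, so both epimers of 5 should converge, and C2 keeps the linalool configuration because the C2–O1 bond stays intact. The step needs carbon rather than oxygen to migrate, and migration toward C10 rather than C6: only carbon migration leaves an oxygen-stabilised cation, and only at the C10 terminus can a proton be lost to aromatise, whereas a shift to the methyl-bearing C6 gives a blocked cation that can only revert. Low temperature and the absence of protic acid should keep the isolated trisubstituted alkene and the tertiary C2–O1 bond from ionising.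

Step 4
Reactants: 6 (2R)-2,7,8-trimethyl-2-(4-methylpent-3-en-1-yl)chroman-6-ol
Product: 7 tert-butyl(dimethyl){[(2R)-2,7,8-trimethyl-2-(4-methylpent-3-en-1-yl)chroman-6-yl]oxy}silane
Conditions: TBSCl, imidazole, DMF, rt
Reagents that add atoms: tert-butyldimethylsilyl chloride, CC(C)(C)[Si](C)(C)Cl
Why: Standard silylation of a phenol masks the acidic, oxidation-prone chromanol hydroxyl for the selenium oxidation and the carbanion chemistry that follow.

Step 5
Reactants: 7 tert-butyl(dimethyl){[(2R)-2,7,8-trimethyl-2-(4-methylpent-3-en-1-yl)chroman-6-yl]oxy}silane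
Product: 8 (2E)-5-[(2R)-6-{[tert-butyl(dimethyl)silyl]oxy}-2,7,8-trimethylchroman-2-yl]-2-methylpent-2-en-1-ol
Conditions: SeO2 (cat.), t-BuOOH, salicylic acid (cat.), CH2Cl2, 0 °C to rt, stopped at partial conversion
Reagents that add atoms: tert-butyl hydroperoxide, CC(C)(C)OO (terminal oxygen source; the oxygen is passed on through SeO2, O=[Se]=O)
Why: Riley-type catalytic SeO2 allylic oxidation (ene reaction, then [2,3]-sigmatropic shift) attacks the only alkene and oxidises the methyl trans to the chain, giving the (E)-2-methylalk-2-en-1-ol as is usual for terminal isopropylidene groups of prenyl chains.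

Step 6
Reactants: 8 (2E)-5-[(2R)-6-{[tert-butyl(dimethyl)silyl]oxy}-2,7,8-trimethylchroman-2-yl]-2-methylpent-2-en-1-ol
Product: 9 {[(2R)-2-[(3E)-5-bromo-4-methylpent-3-en-1-yl]-2,7,8-trimethylchroman-6-yl]oxy}(tert-butyl)dimethylsilane
Conditions: CBr4, PPh3, CH2Cl2, 0 °C
Reagents that add atoms: carbon tetrabromide, BrC(Br)(Br)Br
Why: The Appel reaction converts the primary allylic alcohol into the bromide by SN2 displacement under neutral conditions, without allylic transposition, loss of (E) geometry or cleavage of the aryl silyl ether.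

Step 7
Reactants: 10 (2E,6E)-farnesol
Product: 11 tert-butyl(diphenyl){[(2E,6E)-3,7,11-trimethyldodeca-2,6,10-trien-1-yl]oxy}silane
Conditions: TBDPSCl, imidazole, DMF, rt
Reagents that add atoms: tert-butyldiphenylsilyl chloride, CC(C)(C)[Si](Cl)(c1ccccc1)c1ccccc1
Why: Standard silylation of a primary allylic alcohol gives an ether that is stable to the selenium oxidation, the sulfone carbanion and the palladium/hydride desulfonylation, and that zerovalent palladium cannot ionise.

Step 8
Reactants: 11 tert-butyl(diphenyl){[(2E,6E)-3,7,11-trimethyldodeca-2,6,10-trien-1-yl]oxy}silane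
Product: 12 (2E,6E,10E)-12-{[tert-butyl(diphenyl)silyl]oxy}-2,6,10-trimethyldodeca-2,6,10-trien-1-ol
Conditions: SeO2 (cat.), t-BuOOH, salicylic acid (cat.), CH2Cl2, 0 °C to rt, stopped at partial conversion
Reagents that add atoms: tert-butyl hydroperoxide, CC(C)(C)OO (terminal oxygen source; the oxygen is passed on through SeO2, O=[Se]=O)
Why: Riley-type SeO2 allylic oxidation prefers the terminal isopropylidene group (the alkene next to the silyloxy group is deactivated, the internal one is less reactive) and oxidises its (E)-methyl, a known selectivity for farnesyl derivatives.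

Step 9
Reactants: 12 (2E,6E,10E)-12-{[tert-butyl(diphenyl)silyl]oxy}-2,6,10-trimethyldodeca-2,6,10-trien-1-ol
Product: 13 {[(2E,6E,10E)-12-bromo-3,7,11-trimethyldodeca-2,6,10-trien-1-yl]oxy}(tert-butyl)diphenylsilane
Conditions: CBr4, PPh3, CH2Cl2, 0 °C
Reagents that add atoms: carbon tetrabromide, BrC(Br)(Br)Br
Why: The Appel reaction gives the primary allylic bromide by SN2 displacement with retention of the (E) geometry and leaves the silyl ether intact.

Step 10
Reactants: 14 (2E,6E,10E)-geranylgeraniol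
Product: 16 {[(2E,6E,10E)-3,7,11,15-tetramethylhexadeca-2,6,10,14-tetraen-1-yl]sulfonyl}benzene (geranylgeranyl phenyl sulfone), via geranylgeranyl bromide 15 (not isolated)
Conditions: PBr3, Et2O, −10 °C; concentrate; then PhSO2Na, DMF, rt
Reagents that add atoms: sodium benzenesulfinate, [Na+].[O-]S(=O)c1ccccc1 (PBr3, BrP(Br)Br, puts bromine into 15 only)
Why: Low-temperature bromination of the primary allylic alcohol with PBr3 and SN2 S-alkylation of the sulfinate in DMF both proceed at C1 without touching the (E)-alkenes, a standard entry to prenyl sulfones.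

Step 11
Reactants: 16 geranylgeranyl phenyl sulfone; 13 {[(2E,6E,10E)-12-bromo-3,7,11-trimethyldodeca-2,6,10-trien-1-yl]oxy}(tert-butyl)diphenylsilane
Product: 18 tert-butyl{[(2E,6E,10E,14E,18E,22E)-3,7,11,15,19,23,27-heptamethyl-13-(phenylsulfonyl)octacosa-2,6,10,14,18,22,26-heptaen-1-yl]oxy}diphenylsilane (both configurations at C13), via lithiated sulfone 17 (not isolated)
Conditions: n-BuLi, THF/DMPU, −78 °C; then 13, −78 to −20 °C
Reagents that add atoms: none
Why: The sulfone-stabilised allyl carbanion is alkylated at its α-carbon by the primary allylic bromide (SN2, the classical sulfone coupling of prenyl chains) with all alkene geometries kept; the sulfone-bearing carbon forms unselectively and is removed in step 12.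

Step 12
Reactants: 18 tert-butyl{[(2E,6E,10E,14E,18E,22E)-3,7,11,15,19,23,27-heptamethyl-13-(phenylsulfonyl)octacosa-2,6,10,14,18,22,26-heptaen-1-yl]oxy}diphenylsilane
Product: 19 tert-butyl{[(2E,6E,10E,14E,18E,22E)-3,7,11,15,19,23,27-heptamethyloctacosa-2,6,10,14,18,22,26-heptaen-1-yl]oxy}diphenylsilane
Conditions: PdCl2(dppp) (cat.; dppp = 1,3-bis(diphenylphosphino)propane), LiEt3BH, THF, 0 °C
Reagents that add atoms: none
Why: In this palladium-catalysed reductive desulfonylation, zerovalent palladium ionises the allylic sulfone to a π-allyl complex and hydride is delivered to the less substituted terminus, so the trisubstituted (E)-alkene should stay in place while the silyl ether is inert.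

Step 13
Reactants: 19 tert-butyl{[(2E,6E,10E,14E,18E,22E)-3,7,11,15,19,23,27-heptamethyloctacosa-2,6,10,14,18,22,26-heptaen-1-yl]oxy}diphenylsilane
Product: 20 (2E,6E,10E,14E,18E,22E)-3,7,11,15,19,23,27-heptamethyloctacosa-2,6,10,14,18,22,26-heptaen-1-ol (all-E-heptaprenol)
Conditions: n-Bu4NF, THF, 0 °C to rt
Reagents that add atoms: none
Why: Fluoride-mediated desilylation frees the primary allylic alcohol without affecting the polyene.

Step 14
Reactants: 20 all-E-heptaprenol
Product: 22 {[(2E,6E,10E,14E,18E,22E)-3,7,11,15,19,23,27-heptamethyloctacosa-2,6,10,14,18,22,26-heptaen-1-yl]sulfonyl}benzene (all-E-heptaprenyl phenyl sulfone), via heptaprenyl bromide 21 (not isolated)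
Conditions: PBr3, Et2O, −10 °C; concentrate; then PhSO2Na, DMF, rt
Reagents that add atoms: sodium benzenesulfinate, [Na+].[O-]S(=O)c1ccccc1 (PBr3, BrP(Br)Br, puts bromine into 21 only)
Why: As in step 10, SN2 bromination at C1 followed by SN2 S-alkylation of the sulfinate gives the allylic sulfone with the (E) geometry retained.

Step 15
Reactants: 22 all-E-heptaprenyl phenyl sulfone; 9 {[(2R)-2-[(3E)-5-bromo-4-methylpent-3-en-1-yl]-2,7,8-trimethylchroman-6-yl]oxy}(tert-butyl)dimethylsilane
Product: 24 tert-butyl(dimethyl){[(2R)-2,7,8-trimethyl-2-[(3E,7E,11E,15E,19E,23E,27E)-4,8,12,16,20,24,28,32-octamethyl-6-(phenylsulfonyl)tritriaconta-3,7,11,15,19,23,27,31-octaen-1-yl]chroman-6-yl]oxy}silane (both configurations at C6'), via lithiated heptaprenyl sulfone 23 (not isolated)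
Conditions: n-BuLi, THF/DMPU, −78 °C; then 9, −78 to −20 °C
Reagents that add atoms: none
Why: α-Alkylation of the sulfone-stabilised allyl carbanion by the primary allylic bromide (SN2) forms the C5'–C6' bond with every alkene geometry and C2 untouched; the new sulfone-bearing center forms unselectively and is removed in step 16.

Step 16
Reactants: 24 tert-butyl(dimethyl){[(2R)-2,7,8-trimethyl-2-[(3E,7E,11E,15E,19E,23E,27E)-4,8,12,16,20,24,28,32-octamethyl-6-(phenylsulfonyl)tritriaconta-3,7,11,15,19,23,27,31-octaen-1-yl]chroman-6-yl]oxy}silane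
Product: 25 tert-butyl(dimethyl){[(2R)-2,7,8-trimethyl-2-[(3E,7E,11E,15E,19E,23E,27E)-4,8,12,16,20,24,28,32-octamethyltritriaconta-3,7,11,15,19,23,27,31-octaen-1-yl]chroman-6-yl]oxy}silane
Conditions: PdCl2(dppp) (cat.), LiEt3BH, THF, 0 °C
Reagents that add atoms: none
Why: Palladium-catalysed reductive desulfonylation through the π-allyl complex, with hydride delivery to the less substituted terminus, should remove the sulfone while keeping the C7'=C8' alkene in position and (E), the aryl silyl ether being stable to the hydride.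

Step 17
Reactants: 25 tert-butyl(dimethyl){[(2R)-2,7,8-trimethyl-2-[(3E,7E,11E,15E,19E,23E,27E)-4,8,12,16,20,24,28,32-octamethyltritriaconta-3,7,11,15,19,23,27,31-octaen-1-yl]chroman-6-yl]oxy}silane
Product: 26 plastochromanol 8, (2R)-2,7,8-trimethyl-2-[(3E,7E,11E,15E,19E,23E,27E)-4,8,12,16,20,24,28,32-octamethyltritriaconta-3,7,11,15,19,23,27,31-octaen-1-yl]chroman-6-ol
Conditions: n-Bu4NF, THF, 0 °C, argon
Reagents that add atoms: none
Why: Fluoride cleaves the aryl silyl ether under conditions that affect neither the eight alkenes nor C2, and exclusion of air protects the free chromanol.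

**Compound list**

1 | (R)-linalool | C=C[C@](C)(O)CCC=C(C)C | starting material
2 | 4-bromo-2,3-dimethylphenol | Cc1c(O)ccc(Br)c1C | starting material
3 | 9-[(3S)-3-hydroxy-3,7-dimethyloct-6-en-1-yl]-9-borabicyclo[3.3.1]nonane (same spatial arrangement as 1; the descriptor changes by priority only) | CC(C)=CCC[C@@](C)(O)CCB1C2CCCC1CCC2 | intermediate (not isolated)
4 | 4-[(3R)-3-hydroxy-3,7-dimethyloct-6-en-1-yl]-2,3-dimethylphenol | CC(C)=CCC[C@@](C)(O)CCc1ccc(O)c(C)c1C | intermediate
5 | (2R)-2,6,7-trimethyl-2-(4-methylpent-3-en-1-yl)-1-oxaspiro[4.5]deca-6,9-dien-8-one, both C5 epimers | CC(C)=CCC[C@]1(C)CCC2(C=CC(=O)C(C)=C2C)O1 | intermediate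
6 | (2R)-2,7,8-trimethyl-2-(4-methylpent-3-en-1-yl)chroman-6-ol | CC(C)=CCC[C@]1(C)CCc2cc(O)c(C)c(C)c2O1 | intermediate
7 | tert-butyl(dimethyl){[(2R)-2,7,8-trimethyl-2-(4-methylpent-3-en-1-yl)chroman-6-yl]oxy}silane | CC(C)=CCC[C@]1(C)CCc2cc(O[Si](C)(C)C(C)(C)C)c(C)c(C)c2O1 | intermediate
8 | (2E)-5-[(2R)-6-{[tert-butyl(dimethyl)silyl]oxy}-2,7,8-trimethylchroman-2-yl]-2-methylpent-2-en-1-ol | OC/C(C)=C/CC[C@]1(C)CCc2cc(O[Si](C)(C)C(C)(C)C)c(C)c(C)c2O1 | intermediate
9 | {[(2R)-2-[(3E)-5-bromo-4-methylpent-3-en-1-yl]-2,7,8-trimethylchroman-6-yl]oxy}(tert-butyl)dimethylsilane | BrC/C(C)=C/CC[C@]1(C)CCc2cc(O[Si](C)(C)C(C)(C)C)c(C)c(C)c2O1 | intermediate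
10 | (2E,6E)-farnesol | CC(C)=CCC/C(C)=C/CC/C(C)=C/CO | starting material
11 | tert-butyl(diphenyl){[(2E,6E)-3,7,11-trimethyldodeca-2,6,10-trien-1-yl]oxy}silane | CC(C)=CCC/C(C)=C/CC/C(C)=C/CO[Si](c1ccccc1)(c1ccccc1)C(C)(C)C | intermediate
12 | (2E,6E,10E)-12-{[tert-butyl(diphenyl)silyl]oxy}-2,6,10-trimethyldodeca-2,6,10-trien-1-ol | OC/C(C)=C/CC/C(C)=C/CC/C(C)=C/CO[Si](c1ccccc1)(c1ccccc1)C(C)(C)C | intermediate
13 | {[(2E,6E,10E)-12-bromo-3,7,11-trimethyldodeca-2,6,10-trien-1-yl]oxy}(tert-butyl)diphenylsilane | BrC/C(C)=C/CC/C(C)=C/CC/C(C)=C/CO[Si](c1ccccc1)(c1ccccc1)C(C)(C)C | intermediate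
14 | (2E,6E,10E)-geranylgeraniol | CC(C)=CCC/C(C)=C/CC/C(C)=C/CC/C(C)=C/CO | starting material
15 | (2E,6E,10E)-geranylgeranyl bromide | CC(C)=CCC/C(C)=C/CC/C(C)=C/CC/C(C)=C/CBr | intermediate (not isolated)
16 | geranylgeranyl phenyl sulfone, {[(2E,6E,10E)-3,7,11,15-tetramethylhexadeca-2,6,10,14-tetraen-1-yl]sulfonyl}benzene | CC(C)=CCC/C(C)=C/CC/C(C)=C/CC/C(C)=C/CS(=O)(=O)c1ccccc1 | intermediate
17 | α-lithio geranylgeranyl phenyl sulfone | CC(C)=CCC/C(C)=C/CC/C(C)=C/CC/C(C)=C/C([Li])S(=O)(=O)c1ccccc1 | intermediate (not isolated)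
18 | tert-butyl{[(2E,6E,10E,14E,18E,22E)-3,7,11,15,19,23,27-heptamethyl-13-(phenylsulfonyl)octacosa-2,6,10,14,18,22,26-heptaen-1-yl]oxy}diphenylsilane, both C13 epimers | CC(C)=CCC/C(C)=C/CC/C(C)=C/CC/C(C)=C/C(C/C(C)=C/CC/C(C)=C/CC/C(C)=C/CO[Si](c1ccccc1)(c1ccccc1)C(C)(C)C)S(=O)(=O)c1ccccc1 | intermediate
19 | tert-butyl{[(2E,6E,10E,14E,18E,22E)-3,7,11,15,19,23,27-heptamethyloctacosa-2,6,10,14,18,22,26-heptaen-1-yl]oxy}diphenylsilane | CC(C)=CCC/C(C)=C/CC/C(C)=C/CC/C(C)=C/CC/C(C)=C/CC/C(C)=C/CC/C(C)=C/CO[Si](c1ccccc1)(c1ccccc1)C(C)(C)C | intermediate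
20 | all-E-heptaprenol, (2E,6E,10E,14E,18E,22E)-3,7,11,15,19,23,27-heptamethyloctacosa-2,6,10,14,18,22,26-heptaen-1-ol | CC(C)=CCC/C(C)=C/CC/C(C)=C/CC/C(C)=C/CC/C(C)=C/CC/C(C)=C/CC/C(C)=C/CO | intermediate
21 | all-E-heptaprenyl bromide | CC(C)=CCC/C(C)=C/CC/C(C)=C/CC/C(C)=C/CC/C(C)=C/CC/C(C)=C/CC/C(C)=C/CBr | intermediate (not isolated)
22 | all-E-heptaprenyl phenyl sulfone | CC(C)=CCC/C(C)=C/CC/C(C)=C/CC/C(C)=C/CC/C(C)=C/CC/C(C)=C/CC/C(C)=C/CS(=O)(=O)c1ccccc1 | intermediate
23 | α-lithio all-E-heptaprenyl phenyl sulfone | CC(C)=CCC/C(C)=C/CC/C(C)=C/CC/C(C)=C/CC/C(C)=C/CC/C(C)=C/CC/C(C)=C/C([Li])S(=O)(=O)c1ccccc1 | intermediate (not isolated)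
24 | tert-butyl(dimethyl){[(2R)-2,7,8-trimethyl-2-[(3E,7E,11E,15E,19E,23E,27E)-4,8,12,16,20,24,28,32-octamethyl-6-(phenylsulfonyl)tritriaconta-3,7,11,15,19,23,27,31-octaen-1-yl]chroman-6-yl]oxy}silane, both C6' epimers | CC(C)=CCC/C(C)=C/CC/C(C)=C/CC/C(C)=C/CC/C(C)=C/CC/C(C)=C/CC/C(C)=C/C(C/C(C)=C/CC[C@]1(C)CCc2cc(O[Si](C)(C)C(C)(C)C)c(C)c(C)c2O1)S(=O)(=O)c1ccccc1 | intermediate
25 | tert-butyl(dimethyl){[(2R)-2,7,8-trimethyl-2-[(3E,7E,11E,15E,19E,23E,27E)-4,8,12,16,20,24,28,32-octamethyltritriaconta-3,7,11,15,19,23,27,31-octaen-1-yl]chroman-6-yl]oxy}silane | CC(C)=CCC/C(C)=C/CC/C(C)=C/CC/C(C)=C/CC/C(C)=C/CC/C(C)=C/CC/C(C)=C/CC/C(C)=C/CC[C@]1(C)CCc2cc(O[Si](C)(C)C(C)(C)C)c(C)c(C)c2O1 | intermediate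
26 | plastochromanol 8, (2R)-2,7,8-trimethyl-2-[(3E,7E,11E,15E,19E,23E,27E)-4,8,12,16,20,24,28,32-octamethyltritriaconta-3,7,11,15,19,23,27,31-octaen-1-yl]chroman-6-ol | CC(C)=CCC/C(C)=C/CC/C(C)=C/CC/C(C)=C/CC/C(C)=C/CC/C(C)=C/CC/C(C)=C/CC/C(C)=C/CC[C@]1(C)CCc2cc(O)c(C)c(C)c2O1 | target

**Step count and risks**

Total step count: 17. Longest linear sequence: 10 steps (farnesol 10 through steps 7, 8, 9, 11, 12, 13, 14, 15, 16, 17 to 26). The chroman branch from (R)-linalool is 9 steps.

Steps most likely to fail: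

1. Step 3 (key step). The 1,2-shift may be diverted by oxygen migration, by ionisation of the tertiary C2–O1 bond under the Lewis acid (erosion of configuration at C2 or fragmentation), or by acid-induced reaction of the side-chain alkene. Fallback, setting out from borane 3 (made from 1 as in step 1) and coming back at 6: 3 would be Suzuki-coupled under the step 1 catalyst with 1-bromo-2,5-dimethoxy-3,4-dimethylbenzene F1 (from commercial 1,4-dimethoxy-2,3-dimethylbenzene and N-bromosuccinimide in CH3CN) to give (3R)-1-(2,5-dimethoxy-3,4-dimethylphenyl)-3,7-dimethyloct-6-en-3-ol F2. Oxidative demethylation with (NH4)2Ce(NO3)6 in CH3CN/H2O at 0 °C should give 2-[(3R)-3-hydroxy-3,7-dimethyloct-6-en-1-yl]-5,6-dimethyl-1,4-benzoquinone F3. HC(OCH3)3 in CH3OH with a trace of acid should close the tertiary hydroxyl onto the neighbouring quinone carbonyl as the cyclic mixed ketal (2R)-8a-methoxy-2,7,8-trimethyl-2-(4-methylpent-3-en-1-yl)-2,3,4,8a-tetrahydrochromen-6-one F4. Reduction of F4 with ascorbic acid (or Zn/AcOH) expels methanol and gives 6. The aryl C8a–O1 bond is made by ketalisation, so the C2–O bond is again never broken and the configuration is retained, without any rearrangement.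

2. Step 5. Incomplete conversion, over-oxidation to the enal (which NaBH4 would return to 8) or oxidative attack on the electron-rich chroman ring may make the allylic oxidation inefficient. Fallback, setting out from 7 and coming back at 8: Lemieux–Johnson cleavage of the alkene (OsO4 cat., NaIO4, 2,6-lutidine, dioxane/H2O) should give 3-[(2S)-6-{[tert-butyl(dimethyl)silyl]oxy}-2,7,8-trimethylchroman-2-yl]propanal F5 (same spatial arrangement at C2; the descriptor changes by priority only). Wittig olefination with the stabilised ylide Ph3P=C(CH3)CO2Et in CH2Cl2 should give ethyl (2E)-5-[(2R)-6-{[tert-butyl(dimethyl)silyl]oxy}-2,7,8-trimethylchroman-2-yl]-2-methylpent-2-enoate F6 with the (E) geometry set by the ylide. Reduction with i-Bu2AlH in CH2Cl2 at −78 °C gives 8.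

3. Step 16. Hydride delivery to the wrong terminus of the π-allyl intermediate would move or isomerise the C7'=C8' alkene, and such isomers would be very hard to separate from a C33 polyene. Fallback, setting out from 20 (together with 9) and coming back at 25, with no sulfone at all: Corey–Kim chlorination of 20 (N-chlorosuccinimide, (CH3)2S, CH2Cl2, −40 to 0 °C) should give all-E-heptaprenyl chloride F7. Active barium (from BaI2 and lithium biphenylide, LiC12H10, in THF) at −78 °C should convert F7 into all-E-heptaprenylbarium chloride F8. This allylbarium reagent is known to couple with allylic bromides at the α-carbon of both partners with retention of alkene geometry, so with bromide 9 it should give 25 directly; step 17 then follows.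

**Further compounds**

F1 | step 3 | 1-bromo-2,5-dimethoxy-3,4-dimethylbenzene | COc1cc(Br)c(OC)c(C)c1C
F2 | step 3 | (3R)-1-(2,5-dimethoxy-3,4-dimethylphenyl)-3,7-dimethyloct-6-en-3-ol | CC(C)=CCC[C@@](C)(O)CCc1cc(OC)c(C)c(C)c1OC
F3 | step 3 | 2-[(3R)-3-hydroxy-3,7-dimethyloct-6-en-1-yl]-5,6-dimethyl-1,4-benzoquinone | CC(C)=CCC[C@@](C)(O)CCC1=CC(=O)C(C)=C(C)C1=O
F4 | step 3 | (2R)-8a-methoxy-2,7,8-trimethyl-2-(4-methylpent-3-en-1-yl)-2,3,4,8a-tetrahydrochromen-6-one (either C8a epimer) | CC(C)=CCC[C@]1(C)CCC2=CC(=O)C(C)=C(C)C2(OC)O1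
F5 | step 5 | 3-[(2S)-6-{[tert-butyl(dimethyl)silyl]oxy}-2,7,8-trimethylchroman-2-yl]propanal | O=CCC[C@]1(C)CCc2cc(O[Si](C)(C)C(C)(C)C)c(C)c(C)c2O1
F6 | step 5 | ethyl (2E)-5-[(2R)-6-{[tert-butyl(dimethyl)silyl]oxy}-2,7,8-trimethylchroman-2-yl]-2-methylpent-2-enoate | CCOC(=O)/C(C)=C/CC[C@]1(C)CCc2cc(O[Si](C)(C)C(C)(C)C)c(C)c(C)c2O1
F7 | step 16 | all-E-heptaprenyl chloride | CC(C)=CCC/C(C)=C/CC/C(C)=C/CC/C(C)=C/CC/C(C)=C/CC/C(C)=C/CC/C(C)=C/CCl
F8 | step 16 | all-E-heptaprenylbarium chloride | CC(C)=CCC/C(C)=C/CC/C(C)=C/CC/C(C)=C/CC/C(C)=C/CC/C(C)=C/CC/C(C)=C/C[Ba]Cl
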